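The six-membered ring (C3a, C4, C5, C6, C7, C7a) is closed at the C3a–C4 bond. The step exploits the exocyclic methylene on C4 next to ring-fusion carbon C3a: C4 is generated as a vinyl radical from a 2-bromoalkene and adds 6-exo to C3a of an (E)-enoate, so one operation delivers the ring, the methylene and the C3a stereocentre. The precursor is an open chain in which C5 and C6 come from L-tartrate, and C7 (isopropyl) and C7a (CH2O arm) are set on a butenolide. C5 and C6 bear different silyl groups (TES/TBS) so that the angelate later goes to C5 only.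

Key step: step 15

Remark: atom labels C1–C7a are those of the octahydroinden-2-one core of the target (C1 CHOAc, C2 C=O, C3 CH2, C3a/C7a ring fusion, C4 C=CH2, C5 CHOAng, C6 CHOH, C7 CH-i-Pr) and are kept for every intermediate; commercial dimethyl 2,3-O-isopropylidene-L-tartrate is taken as the L-tartrate building block.

Step 1
Reactants: 1 dimethyl 2,3-O-isopropylidene-L-tartrate; 2 methyltriphenylphosphonium bromide
Product: 4 (4S,5S)-4,5-diethenyl-2,2-dimethyl-1,3-dioxolane, via dialdehyde acetonide 3 (not isolated)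
Conditions: i-Bu2AlH (2.1 equiv), PhMe, −78 °C; then Ph3P=CH2 [from 2 (2.6 equiv), KN(SiMe3)2, THF], −78 °C → rt
Reagents that add atoms: methyltriphenylphosphonium bromide, C[P+](c1ccccc1)(c1ccccc1)c1ccccc1.[Br-]
Why: One-pot half-reduction/Wittig methylenation, in which each ester is held as its aluminium hemiacetal at −78 °C and releases aldehyde only as the ylide consumes it, so the two tartrate stereocentres (future C5 and C6) should not epimerise and no new stereocentre is formed.

Step 2
Reactants: 4 (4S,5S)-4,5-diethenyl-2,2-dimethyl-1,3-dioxolane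
Product: 5 (3S,4S)-hexa-1,5-diene-3,4-diol
Conditions: 1 M aq HCl, MeOH, rt
Reagents that add atoms: none
Why: Acid-catalysed acetal hydrolysis frees the C2-symmetric diol without touching either carbinol configuration.

Step 3
Reactants: 5 (3S,4S)-hexa-1,5-diene-3,4-diol
Product: 6 (3S,4S)-4-(triethylsilyloxy)hexa-1,5-dien-3-ol
Conditions: Et3SiCl (1.0 equiv), imidazole, CH2Cl2, −30 → 0 °C
Reagents that add atoms: chlorotriethylsilane, CC[Si](Cl)(CC)CC
Why: Mono-silylation of a C2-symmetric diol, in which both hydroxyls are equivalent so that one equivalent of silyl chloride should give a single mono-ether (the oxygen that becomes C5–O), the first silyl group slowing the second silylation.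

Step 4
Reactants: 6 (3S,4S)-4-(triethylsilyloxy)hexa-1,5-dien-3-ol; 7 acryloyl chloride
Product: 8 (3S,4S)-4-(triethylsilyloxy)hexa-1,5-dien-3-yl prop-2-enoate
Conditions: acryloyl chloride, i-Pr2NEt, DMAP (cat.), CH2Cl2, −20 → 0 °C
Reagents that add atoms: acryloyl chloride, C=CC(=O)Cl
Why: O-acylation of the remaining secondary alcohol (future C6–O) with an acid chloride under amine base, where a silyl shift between the two oxygens would only regenerate the same compound.

Step 5
Reactants: 8 (3S,4S)-4-(triethylsilyloxy)hexa-1,5-dien-3-yl prop-2-enoate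
Product: 9 (5S)-5-[(1S)-1-(triethylsilyloxy)prop-2-en-1-yl]furan-2(5H)-one
Conditions: second-generation Grubbs catalyst (H2IMes)(PCy3)Cl2Ru=CHPh (5 mol %), CH2Cl2 (0.005 M), 40 °C
Reagents that add atoms: none
Why: Ring-closing metathesis of an allyl acrylate to a butenolide, in which the five-membered lactone should close through the vinyl group on the acyloxy carbon faster than a six-membered lactone can form through the vinyl group shielded by the silyloxy substituent, with no stereocentre changed.

Step 6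
Reactants: 9 (5S)-5-[(1S)-1-(triethylsilyloxy)prop-2-en-1-yl]furan-2(5H)-one; 10 isopropylmagnesium bromide
Product: 11 (4R,5S)-4-(propan-2-yl)-5-[(1S)-1-(triethylsilyloxy)prop-2-en-1-yl]oxolan-2-one
Conditions: i-PrMgBr (2.2 equiv), CuBr·SMe2 (1.1 equiv), THF, −78 → −40 °C; aq NH4Cl
Reagents that add atoms: isopropylmagnesium bromide, CC(C)[Mg]Br
Why: Conjugate addition of an organocuprate to a butenolide, in which the isopropyl group should add to C7 on the face opposite the C6 side chain and so give the trans-4,5-disubstituted lactone.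

Step 7
Reactants: 11 (4R,5S)-4-(propan-2-yl)-5-[(1S)-1-(triethylsilyloxy)prop-2-en-1-yl]oxolan-2-one
Product: 12 (4R,5S)-5-[(1R)-2,3-dibromo-1-(triethylsilyloxy)propyl]-4-(propan-2-yl)oxolan-2-one (both epimers at the CHBr carbon)
Conditions: Br2 (1.05 equiv), CH2Cl2, −78 °C
Reagents that add atoms: bromine, BrBr
Why: Electrophilic addition of bromine to the only alkene gives the vicinal dibromide, whose new CHBr centre forms as a mixture that is erased in the next step.

Step 8
Reactants: 12 (4R,5S)-5-[(1R)-2,3-dibromo-1-(triethylsilyloxy)propyl]-4-(propan-2-yl)oxolan-2-one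
Product: 13 (4R,5S)-5-[(1R)-2-bromo-1-(triethylsilyloxy)prop-2-en-1-yl]-4-(propan-2-yl)oxolan-2-one
Conditions: DBU (3 equiv), DMF, 60 °C
Reagents that add atoms: none
Why: Base-induced E2 dehydrobromination, in which DBU removes the C4 hydrogen (acidified by its own bromine and by the neighbouring silyloxy-bearing carbon) and expels the terminal bromide, so that the 2-bromo-1-alkene should form and not the 1-bromoalkene.

Step 9
Reactants: 13 (4R,5S)-5-[(1R)-2-bromo-1-(triethylsilyloxy)prop-2-en-1-yl]-4-(propan-2-yl)oxolan-2-one; 14 formaldehyde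
Product: 16 (3R,4S,5S)-5-[(1R)-2-bromo-1-(triethylsilyloxy)prop-2-en-1-yl]-3-(hydroxymethyl)-4-(propan-2-yl)oxolan-2-one, via lithium enolate 15 (not isolated)
Conditions: LiN(SiMe3)2 (1.1 equiv), THF, −78 °C; then CH2O (gas, from cracked paraformaldehyde), −78 → −40 °C; aq NH4Cl
Reagents that add atoms: formaldehyde, C=O
Why: Aldol hydroxymethylation of a lactone enolate, in which formaldehyde should approach the enolate face opposite the adjacent isopropyl group and so set C7a trans to C7, while LiN(SiMe3)2 at −78 °C leaves the bromoalkene alone.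

Step 10
Reactants: 16 (3R,4S,5S)-5-[(1R)-2-bromo-1-(triethylsilyloxy)prop-2-en-1-yl]-3-(hydroxymethyl)-4-(propan-2-yl)oxolan-2-one
Product: 17 (3R,4S,5S)-5-[(1R)-2-bromo-1-(triethylsilyloxy)prop-2-en-1-yl]-4-(propan-2-yl)-3-[(triethylsilyloxy)methyl]oxolan-2-one
Conditions: Et3SiCl, imidazole, CH2Cl2, 0 °C
Reagents that add atoms: chlorotriethylsilane, CC[Si](Cl)(CC)CC
Why: Silylation of the primary alcohol with a silyl chloride under neutral conditions, a primary triethylsilyl ether being chosen because it can later be oxidised directly to the aldehyde.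

Step 11
Reactants: 17 (3R,4S,5S)-5-[(1R)-2-bromo-1-(triethylsilyloxy)prop-2-en-1-yl]-4-(propan-2-yl)-3-[(triethylsilyloxy)methyl]oxolan-2-one
Product: 18 (2R,3S,4S,5R)-6-bromo-4-hydroxy-N-methoxy-N-methyl-3-(propan-2-yl)-5-(triethylsilyloxy)-2-[(triethylsilyloxy)methyl]hept-6-enamide
Conditions: MeNH(OMe)·HCl (3 equiv), AlMe3 (3 equiv), CH2Cl2, 0 °C → rt; aq potassium sodium tartrate
Reagents that add atoms: N,O-dimethylhydroxylamine hydrochloride, CNOC.Cl
Why: Aluminium amide aminolysis of the lactone (Weinreb amide formation) opens the ring at the acyl carbon C3a and frees only the C6 hydroxyl, which thereby differs from the already silylated C5 oxygen, with no stereocentre touched.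

Step 12
Reactants: 18 (2R,3S,4S,5R)-6-bromo-4-hydroxy-N-methoxy-N-methyl-3-(propan-2-yl)-5-(triethylsilyloxy)-2-[(triethylsilyloxy)methyl]hept-6-enamide
Product: 19 (2R,3S,4S,5R)-6-bromo-4-(tert-butyldimethylsilyloxy)-N-methoxy-N-methyl-3-(propan-2-yl)-5-(triethylsilyloxy)-2-[(triethylsilyloxy)methyl]hept-6-enamide
Conditions: t-BuMe2SiOTf, 2,6-lutidine, CH2Cl2, −78 → 0 °C (crude 18 used at once)
Reagents that add atoms: tert-butyldimethylsilyl trifluoromethanesulfonate, CC(C)(C)[Si](C)(C)OS(=O)(=O)C(F)(F)F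
Why: Silylation of a hindered secondary alcohol with a silyl triflate traps the hydroxy amide before it can relactonise and puts on C6 a silyl group more robust than the one on C5.

Step 13
Reactants: 19 (2R,3S,4S,5R)-6-bromo-4-(tert-butyldimethylsilyloxy)-N-methoxy-N-methyl-3-(propan-2-yl)-5-(triethylsilyloxy)-2-[(triethylsilyloxy)methyl]hept-6-enamide
Product: 20 (2R,3S,4S,5R)-6-bromo-4-(tert-butyldimethylsilyloxy)-3-(propan-2-yl)-5-(triethylsilyloxy)-2-[(triethylsilyloxy)methyl]hept-6-enal
Conditions: i-Bu2AlH (1.5 equiv), THF, −78 °C; aq potassium sodium tartrate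
Reagents that add atoms: none
Why: Hydride reduction of a Weinreb amide stops at the aldehyde through the chelated tetrahedral intermediate, and the low temperature protects the α-stereocentre C7a.

Step 14
Reactants: 20 (2R,3S,4S,5R)-6-bromo-4-(tert-butyldimethylsilyloxy)-3-(propan-2-yl)-5-(triethylsilyloxy)-2-[(triethylsilyloxy)methyl]hept-6-enal; 21 methyl (triphenylphosphoranylidene)acetate
Product: 22 methyl (2E,4R,5S,6S,7R)-8-bromo-6-(tert-butyldimethylsilyloxy)-5-(propan-2-yl)-7-(triethylsilyloxy)-4-[(triethylsilyloxy)methyl]nona-2,8-dienoate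
Conditions: Ph3P=CHCO2Me (2 equiv), PhMe, 60 °C
Reagents that add atoms: methyl (triphenylphosphoranylidene)acetate, COC(=O)C=P(c1ccccc1)(c1ccccc1)c1ccccc1
Why: Wittig olefination with a stabilised ylide under base-free conditions should give the (E)-enoate without epimerising C7a or eliminating the β-silyloxy group.

Step 15
Reactants: 22 methyl (2E,4R,5S,6S,7R)-8-bromo-6-(tert-butyldimethylsilyloxy)-5-(propan-2-yl)-7-(triethylsilyloxy)-4-[(triethylsilyloxy)methyl]nona-2,8-dienoate
Product: 23 methyl 2-[(1R,3S,4S,5S,6R)-4-(tert-butyldimethylsilyloxy)-2-methylidene-5-(propan-2-yl)-3-(triethylsilyloxy)-6-[(triethylsilyloxy)methyl]cyclohexyl]acetate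
Conditions: Bu3SnH (1.5 equiv), AIBN (0.2 equiv), syringe pump over 6 h, PhH (0.005 M), 80 °C
Reagents that add atoms: none
Why: A stannyl radical abstracts bromine from C4 to give a σ-vinyl radical that adds to the enoate β-carbon C3a, and the resulting α-ester radical at C3 is reduced by the stannane; the closest known reaction type is the tin hydride-mediated cyclisation of a vinyl radical onto an α,β-unsaturated ester. The cyclohexane ring (C3a–C4–C5–C6–C7–C7a) closes in the 6-exo-trig mode and the exocyclic methylene is present as soon as the ring exists. The one new stereocentre, C3a, should be set by a chair transition state in which the C7 isopropyl group, the C7a CH2OSiEt3 arm and the C3a=C3 unit are equatorial, which puts C3 trans to C1 (3aR). The same chair holds the C5 and C6 silyloxy groups axial, the arrangement that bulky vicinal trans-silyl ethers prefer and that avoids allylic strain between the C5 oxygen and the new methylene. The step needs attack at C3a (6-exo) and not at C3 (7-endo), which the polarity match between the nucleophilic vinyl radical and the electron-poor β-carbon secures. It also needs cyclisation to outrun direct reduction and hydrogen-atom transfer, for which slow stannane addition at high dilution is used and the precursor carries only silyl ethers (no benzylic C–H) within reach of C4.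

Step 16
Reactants: 23 methyl 2-[(1R,3S,4S,5S,6R)-4-(tert-butyldimethylsilyloxy)-2-methylidene-5-(propan-2-yl)-3-(triethylsilyloxy)-6-[(triethylsilyloxy)methyl]cyclohexyl]acetate
Product: 24 2-[(1R,3S,4S,5S,6R)-4-(tert-butyldimethylsilyloxy)-2-methylidene-5-(propan-2-yl)-3-(triethylsilyloxy)-6-[(triethylsilyloxy)methyl]cyclohexyl]ethan-1-ol
Conditions: i-Bu2AlH (2.5 equiv), CH2Cl2, −78 → 0 °C; aq potassium sodium tartrate
Reagents that add atoms: none
Why: Hydride reduction of the methyl ester to the primary alcohol, to which the silyl ethers and the 1,1-disubstituted alkene are inert.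

Step 17
Reactants: 24 2-[(1R,3S,4S,5S,6R)-4-(tert-butyldimethylsilyloxy)-2-methylidene-5-(propan-2-yl)-3-(triethylsilyloxy)-6-[(triethylsilyloxy)methyl]cyclohexyl]ethan-1-ol
Product: 25 (1R,2S,3S,4S,6R)-3-(tert-butyldimethylsilyloxy)-5-methylidene-6-(2-oxoethyl)-2-(propan-2-yl)-4-(triethylsilyloxy)cyclohexane-1-carbaldehyde
Conditions: (COCl)2 (5 equiv), DMSO (10 equiv), CH2Cl2, −78 → −30 °C; then Et3N, −78 → 0 °C
Reagents that add atoms: none
Why: Swern oxidation converts both the free C2 alcohol and the primary triethylsilyl ether at C1 (a group known to be cleaved and oxidised under these conditions) into aldehydes while the secondary silyl ethers at C5 and C6 survive, and C7a should stay equatorial because its epimer would place the formyl group syn-axial to the C6 oxygen.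

Step 18
Reactants: 25 (1R,2S,3S,4S,6R)-3-(tert-butyldimethylsilyloxy)-5-methylidene-6-(2-oxoethyl)-2-(propan-2-yl)-4-(triethylsilyloxy)cyclohexane-1-carbaldehyde
Product: 26 (1R,3aR,5S,6S,7S,7aR)-6-(tert-butyldimethylsilyloxy)-1-hydroxy-4-methylidene-7-(propan-2-yl)-5-(triethylsilyloxy)octahydro-2H-inden-2-one
Conditions: 3-ethyl-5-(2-hydroxyethyl)-4-methylthiazolium bromide (20 mol %), DBU (40 mol %), degassed THF/t-BuOH (0.01 M), 40 °C
Reagents that add atoms: none
Why: Intramolecular NHC-catalysed acyloin (crossed benzoin) condensation closes the cyclopentane at C1–C2, the acyl-anion equivalent forming at the unbranched C2 aldehyde and adding to the branched C1 aldehyde so that C2 becomes the ketone, and the C1 carbinol, which can epimerise through the enediol under the basic conditions, should settle as the pseudo-equatorial alcohol cis to the C7a hydrogen (1R), the 2-keto-1-hydroxy arrangement on which ring D ketols of steroids converge.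

Step 19
Reactants: 26 (1R,3aR,5S,6S,7S,7aR)-6-(tert-butyldimethylsilyloxy)-1-hydroxy-4-methylidene-7-(propan-2-yl)-5-(triethylsilyloxy)octahydro-2H-inden-2-one; 27 acetic anhydride
Product: 28 (1R,3aR,5S,6S,7S,7aR)-6-(tert-butyldimethylsilyloxy)-4-methylidene-2-oxo-7-(propan-2-yl)-5-(triethylsilyloxy)octahydro-1H-inden-1-yl acetate
Conditions: Ac2O, pyridine, DMAP (cat.), CH2Cl2, 0 °C → rt
Reagents that add atoms: acetic anhydride, CC(=O)OC(C)=O
Why: DMAP-catalysed acetylation of the only free hydroxyl proceeds with retention at C1.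

Step 20
Reactants: 28 (1R,3aR,5S,6S,7S,7aR)-6-(tert-butyldimethylsilyloxy)-4-methylidene-2-oxo-7-(propan-2-yl)-5-(triethylsilyloxy)octahydro-1H-inden-1-yl acetate
Product: 29 (1R,3aR,5S,6S,7S,7aR)-6-(tert-butyldimethylsilyloxy)-5-hydroxy-4-methylidene-2-oxo-7-(propan-2-yl)octahydro-1H-inden-1-yl acetate
Conditions: HF·pyridine, pyridine, THF, 0 °C
Reagents that add atoms: none
Why: Buffered fluoride-mediated desilylation should remove the triethylsilyl ether at C5 much faster than the hindered tert-butyldimethylsilyl ether at C6, exposing a single hydroxyl.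

Step 21
Reactants: 29 (1R,3aR,5S,6S,7S,7aR)-6-(tert-butyldimethylsilyloxy)-5-hydroxy-4-methylidene-2-oxo-7-(propan-2-yl)octahydro-1H-inden-1-yl acetate; 30 angelic acid
Product: 32 (1R,3aR,5S,6S,7S,7aR)-1-acetoxy-6-(tert-butyldimethylsilyloxy)-4-methylidene-2-oxo-7-(propan-2-yl)octahydro-1H-inden-5-yl (2Z)-2-methylbut-2-enoate, via mixed anhydride 31 (not isolated)
Conditions: 30, 2,4,6-trichlorobenzoyl chloride, Et3N, PhMe, rt; then 29, PhMe, 75 °C
Reagents that add atoms: angelic acid, C/C=C(/C)C(=O)O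
Why: Yamaguchi esterification through the preformed mixed anhydride acylates the only free hydroxyl (C5) and, run without a nucleophilic catalyst, should keep the (Z)-geometry of the angelate.

Step 22
Reactants: 32 (1R,3aR,5S,6S,7S,7aR)-1-acetoxy-6-(tert-butyldimethylsilyloxy)-4-methylidene-2-oxo-7-(propan-2-yl)octahydro-1H-inden-5-yl (2Z)-2-methylbut-2-enoate
Product: 33 (1R,3aR,5S,6S,7S,7aR)-1-acetoxy-6-hydroxy-4-methylidene-2-oxo-7-(propan-2-yl)octahydro-1H-inden-5-yl (2Z)-2-methylbut-2-enoate (CNP0317011.1)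
Conditions: HF·pyridine, THF, 0 °C → rt
Reagents that add atoms: none
Why: Fluoride-mediated desilylation frees the C6 hydroxyl under mildly acidic conditions that leave both esters and the α-acetoxy ketone intact, and the trans-diaxial C5/C6 oxygens cannot exchange the acyl group.

Compound list

1 | dimethyl (4R,5R)-2,2-dimethyl-1,3-dioxolane-4,5-dicarboxylate (dimethyl 2,3-O-isopropylidene-L-tartrate) | COC(=O)[C@@H]1OC(C)(C)O[C@H]1C(=O)OC | starting material
2 | methyltriphenylphosphonium bromide | C[P+](c1ccccc1)(c1ccccc1)c1ccccc1.[Br-] | starting material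
3 | (4R,5R)-2,2-dimethyl-1,3-dioxolane-4,5-dicarbaldehyde (held as its aluminium hemiacetal) | O=C[C@@H]1OC(C)(C)O[C@H]1C=O | intermediate
4 | (4S,5S)-4,5-diethenyl-2,2-dimethyl-1,3-dioxolane | C=C[C@@H]1OC(C)(C)O[C@H]1C=C | intermediate
5 | (3S,4S)-hexa-1,5-diene-3,4-diol | C=C[C@H](O)[C@@H](O)C=C | intermediate
6 | (3S,4S)-4-(triethylsilyloxy)hexa-1,5-dien-3-ol | C=C[C@H](O[Si](CC)(CC)CC)[C@@H](O)C=C | intermediate
7 | acryloyl chloride | C=CC(=O)Cl | starting material
8 | (3S,4S)-4-(triethylsilyloxy)hexa-1,5-dien-3-yl prop-2-enoate | C=C[C@H](O[Si](CC)(CC)CC)[C@@H](OC(=O)C=C)C=C | intermediate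
9 | (5S)-5-[(1S)-1-(triethylsilyloxy)prop-2-en-1-yl]furan-2(5H)-one | C=C[C@H](O[Si](CC)(CC)CC)[C@@H]1C=CC(=O)O1 | intermediate
10 | isopropylmagnesium bromide | CC(C)[Mg]Br | starting material
11 | (4R,5S)-4-(propan-2-yl)-5-[(1S)-1-(triethylsilyloxy)prop-2-en-1-yl]oxolan-2-one | C=C[C@H](O[Si](CC)(CC)CC)[C@@H]1[C@@H](C(C)C)CC(=O)O1 | intermediate
12 | (4R,5S)-5-[(1R)-2,3-dibromo-1-(triethylsilyloxy)propyl]-4-(propan-2-yl)oxolan-2-one (both epimers at the CHBr carbon) | BrCC(Br)[C@H](O[Si](CC)(CC)CC)[C@@H]1[C@@H](C(C)C)CC(=O)O1 | intermediate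
13 | (4R,5S)-5-[(1R)-2-bromo-1-(triethylsilyloxy)prop-2-en-1-yl]-4-(propan-2-yl)oxolan-2-one | C=C(Br)[C@H](O[Si](CC)(CC)CC)[C@@H]1[C@@H](C(C)C)CC(=O)O1 | intermediate
14 | formaldehyde | C=O | starting material
15 | lithium enolate of 13 | C=C(Br)[C@H](O[Si](CC)(CC)CC)[C@@H]1[C@@H](C(C)C)C=C(O[Li])O1 | intermediate
16 | (3R,4S,5S)-5-[(1R)-2-bromo-1-(triethylsilyloxy)prop-2-en-1-yl]-3-(hydroxymethyl)-4-(propan-2-yl)oxolan-2-one | C=C(Br)[C@H](O[Si](CC)(CC)CC)[C@@H]1[C@@H](C(C)C)[C@H](CO)C(=O)O1 | intermediate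
17 | (3R,4S,5S)-5-[(1R)-2-bromo-1-(triethylsilyloxy)prop-2-en-1-yl]-4-(propan-2-yl)-3-[(triethylsilyloxy)methyl]oxolan-2-one | C=C(Br)[C@H](O[Si](CC)(CC)CC)[C@@H]1[C@@H](C(C)C)[C@H](CO[Si](CC)(CC)CC)C(=O)O1 | intermediate
18 | (2R,3S,4S,5R)-6-bromo-4-hydroxy-N-methoxy-N-methyl-3-(propan-2-yl)-5-(triethylsilyloxy)-2-[(triethylsilyloxy)methyl]hept-6-enamide | C=C(Br)[C@H](O[Si](CC)(CC)CC)[C@@H](O)[C@@H](C(C)C)[C@H](CO[Si](CC)(CC)CC)C(=O)N(C)OC | intermediate
19 | (2R,3S,4S,5R)-6-bromo-4-(tert-butyldimethylsilyloxy)-N-methoxy-N-methyl-3-(propan-2-yl)-5-(triethylsilyloxy)-2-[(triethylsilyloxy)methyl]hept-6-enamide | C=C(Br)[C@H](O[Si](CC)(CC)CC)[C@@H](O[Si](C)(C)C(C)(C)C)[C@@H](C(C)C)[C@H](CO[Si](CC)(CC)CC)C(=O)N(C)OC | intermediate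
20 | (2R,3S,4S,5R)-6-bromo-4-(tert-butyldimethylsilyloxy)-3-(propan-2-yl)-5-(triethylsilyloxy)-2-[(triethylsilyloxy)methyl]hept-6-enal | C=C(Br)[C@H](O[Si](CC)(CC)CC)[C@@H](O[Si](C)(C)C(C)(C)C)[C@@H](C(C)C)[C@H](CO[Si](CC)(CC)CC)C=O | intermediate
21 | methyl (triphenylphosphoranylidene)acetate | COC(=O)C=P(c1ccccc1)(c1ccccc1)c1ccccc1 | starting material
22 | methyl (2E,4R,5S,6S,7R)-8-bromo-6-(tert-butyldimethylsilyloxy)-5-(propan-2-yl)-7-(triethylsilyloxy)-4-[(triethylsilyloxy)methyl]nona-2,8-dienoate (key-step precursor) | C=C(Br)[C@H](O[Si](CC)(CC)CC)[C@@H](O[Si](C)(C)C(C)(C)C)[C@@H](C(C)C)[C@H](CO[Si](CC)(CC)CC)/C=C/C(=O)OC | intermediate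
23 | methyl 2-[(1R,3S,4S,5S,6R)-4-(tert-butyldimethylsilyloxy)-2-methylidene-5-(propan-2-yl)-3-(triethylsilyloxy)-6-[(triethylsilyloxy)methyl]cyclohexyl]acetate (key-step product) | C=C1[C@H](CC(=O)OC)[C@@H](CO[Si](CC)(CC)CC)[C@H](C(C)C)[C@H](O[Si](C)(C)C(C)(C)C)[C@H]1O[Si](CC)(CC)CC | intermediate
24 | 2-[(1R,3S,4S,5S,6R)-4-(tert-butyldimethylsilyloxy)-2-methylidene-5-(propan-2-yl)-3-(triethylsilyloxy)-6-[(triethylsilyloxy)methyl]cyclohexyl]ethan-1-ol | C=C1[C@H](CCO)[C@@H](CO[Si](CC)(CC)CC)[C@H](C(C)C)[C@H](O[Si](C)(C)C(C)(C)C)[C@H]1O[Si](CC)(CC)CC | intermediate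
25 | (1R,2S,3S,4S,6R)-3-(tert-butyldimethylsilyloxy)-5-methylidene-6-(2-oxoethyl)-2-(propan-2-yl)-4-(triethylsilyloxy)cyclohexane-1-carbaldehyde | C=C1[C@H](CC=O)[C@@H](C=O)[C@H](C(C)C)[C@H](O[Si](C)(C)C(C)(C)C)[C@H]1O[Si](CC)(CC)CC | intermediate
26 | (1R,3aR,5S,6S,7S,7aR)-6-(tert-butyldimethylsilyloxy)-1-hydroxy-4-methylidene-7-(propan-2-yl)-5-(triethylsilyloxy)octahydro-2H-inden-2-one | C=C1[C@@H]2CC(=O)[C@H](O)[C@H]2[C@H](C(C)C)[C@H](O[Si](C)(C)C(C)(C)C)[C@H]1O[Si](CC)(CC)CC | intermediate
27 | acetic anhydride | CC(=O)OC(C)=O | starting material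
28 | (1R,3aR,5S,6S,7S,7aR)-6-(tert-butyldimethylsilyloxy)-4-methylidene-2-oxo-7-(propan-2-yl)-5-(triethylsilyloxy)octahydro-1H-inden-1-yl acetate | C=C1[C@@H]2CC(=O)[C@H](OC(C)=O)[C@H]2[C@H](C(C)C)[C@H](O[Si](C)(C)C(C)(C)C)[C@H]1O[Si](CC)(CC)CC | intermediate
29 | (1R,3aR,5S,6S,7S,7aR)-6-(tert-butyldimethylsilyloxy)-5-hydroxy-4-methylidene-2-oxo-7-(propan-2-yl)octahydro-1H-inden-1-yl acetate | C=C1[C@@H]2CC(=O)[C@H](OC(C)=O)[C@H]2[C@H](C(C)C)[C@H](O[Si](C)(C)C(C)(C)C)[C@H]1O | intermediate
30 | angelic acid, (2Z)-2-methylbut-2-enoic acid | C/C=C(/C)C(=O)O | starting material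
31 | (2Z)-2-methylbut-2-enoic 2,4,6-trichlorobenzoic anhydride | C/C=C(/C)C(=O)OC(=O)c1c(Cl)cc(Cl)cc1Cl | intermediate
32 | (1R,3aR,5S,6S,7S,7aR)-1-acetoxy-6-(tert-butyldimethylsilyloxy)-4-methylidene-2-oxo-7-(propan-2-yl)octahydro-1H-inden-5-yl (2Z)-2-methylbut-2-enoate | C=C1[C@@H]2CC(=O)[C@H](OC(C)=O)[C@H]2[C@H](C(C)C)[C@H](O[Si](C)(C)C(C)(C)C)[C@H]1OC(=O)/C(C)=C\C | intermediate
33 | (1R,3aR,5S,6S,7S,7aR)-1-acetoxy-6-hydroxy-4-methylidene-2-oxo-7-(propan-2-yl)octahydro-1H-inden-5-yl (2Z)-2-methylbut-2-enoate | C=C1[C@@H]2CC(=O)[C@H](OC(C)=O)[C@H]2[C@H](C(C)C)[C@H](O)[C@H]1OC(=O)/C(C)=C\C | target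

Total step count: 22. Longest linear sequence: 22 steps (1 → 33); the route is fully linear.

Steps most likely to fail

Step 15. The vinyl radical may be reduced by the stannane, or may abstract a hydrogen atom (1,5 from C7–H) before it closes the ring, and the chair preference that fixes C3a may be incomplete. As a fallback, the same C3a–C4 bond would be formed from 22 by an organonickel route instead of a radical one. This is a reductive cyclisation with zerovalent nickel, Ni(cod)2 (2 equiv), Et3N, MeCN, rt, in which oxidative addition into the C4–Br bond is followed by 6-exo insertion of the enoate and protonolysis of the nickel enolate. It comes back to the route at 23 with no new compound, F0.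

Step 18. Intermolecular acyloin or aldol reaction may compete with ring closure, and equilibration at C1 may stall or favour the alcohol on the face trans to the C7a hydrogen. As a fallback, closure of 25 would be run briefly with Et3N in place of DBU and the kinetic product, the C1 epimer of 26, (1S)-ketol F1, would be isolated. Mitsunobu reaction of F1 (PPh3, DIAD, AcOH, THF, 0 °C → rt) would then introduce the acetate with inversion at C1 and rejoin the route at 28, so that C1 is fixed by SN2 displacement instead of by equilibration.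

Step 21. Acylation of the hindered axial C5 alcohol may be slow enough for the activated angelate to isomerise from (Z) to (E), giving the tiglate, and prolonged heating with amine may disturb the α-acetoxy ketone. As a fallback, the angelate would be built on the molecule instead of being transferred. From 29 the C5 alcohol would be esterified with 2-[bis(2,2,2-trifluoroethoxy)phosphoryl]propanoic acid (DCC, DMAP, CH2Cl2, 0 °C) to give the phosphonate ester F2. A Still–Gennari olefination of F2 (KN(SiMe3)2 (1.0 equiv), 18-crown-6, THF, −78 °C; then acetaldehyde) should then give the (Z)-2-methylbut-2-enoate and rejoin the route at 32; the phosphonate is far more acidic than the ketone, so one equivalent of base should deprotonate it selectively.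

Further compounds

F0 | step 15 | none | none
F1 | step 18 | (1S,3aR,5S,6S,7S,7aR)-6-(tert-butyldimethylsilyloxy)-1-hydroxy-4-methylidene-7-(propan-2-yl)-5-(triethylsilyloxy)octahydro-2H-inden-2-one | C=C1[C@@H]2CC(=O)[C@@H](O)[C@H]2[C@H](C(C)C)[C@H](O[Si](C)(C)C(C)(C)C)[C@H]1O[Si](CC)(CC)CC
F2 | step 21 | (1R,3aR,5S,6S,7S,7aR)-1-acetoxy-6-(tert-butyldimethylsilyloxy)-4-methylidene-2-oxo-7-(propan-2-yl)octahydro-1H-inden-5-yl 2-[bis(2,2,2-trifluoroethoxy)phosphoryl]propanoate (both epimers at the phosphonate carbon) | C=C1[C@@H]2CC(=O)[C@H](OC(C)=O)[C@H]2[C@H](C(C)C)[C@H](O[Si](C)(C)C(C)(C)C)[C@H]1OC(=O)C(C)P(=O)(OCC(F)(F)F)OCC(F)(F)F
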